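**Retrosynthetic overview**

1. Labels: ring carbons C1–C14 follow the target SMILES (C1 = C(=CH2), C5 = CHMe, C6 = CHOH, C7 = CH–O of the lactone, C8 = lactone β-CH, C10/C11 = oxirane, C14 = CHOH); C15 is the lactone α-carbon.
2. Last operation: fluoride removes the C14 silyl ether and eliminates methanesulfinate from a sulfinate-masked lactone, which unveils the α-methylene-γ-butyrolactone.
3. Key disconnection C2–C3: the 14-membered carbocycle is closed by a radical allyl-transfer (addition–fragmentation) macrocyclization of a C3 primary alkyl radical onto a 2-(methylsulfonylmethyl)allyl unit; the same event creates the C1 exocyclic methylene.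
4. The acyclic precursor comes from a Shi epoxidation (C10–C11) and a chelation-controlled indium Barbier allylation/lactonization (C7–C8). The West α-hydroxy aldehyde comes from Brown (Z)-crotylboration of 2,2-dimethoxyacetaldehyde. The East (Z)-2-(bromomethyl)enoate comes from pent-4-ynal by asymmetric Nozaki–Hiyama–Kishi alkenylation, Zr-catalysed carboalumination/oxirane opening and vinylalumination.
5. Ring order: γ-lactone (step 10), then oxirane (step 12), then the 14-membered carbocycle (step 13).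

Assumption: the SMILES is read as 5S,6R,7R,8S,10R,11R,14R (labels as above; cis-fused lactone, oxirane derived from an E-alkene); 2,2-dimethoxyacetaldehyde is used as the dried monomer and pent-4-ynal as bought.

**Route**

Step 1
Reactants: 1 2,2-dimethoxyacetaldehyde; 2 (Z)-but-2-ene
Product: 6 (2R,3S)-1,1-dimethoxy-3-methylpent-4-en-2-ol, via (Z)-crotylpotassium 3 (not isolated), via (Z)-crotyldiisopinocampheylborane 4 (not isolated), via borinate ester 5 (not isolated)
Conditions: 2, KOtBu, n-BuLi, THF, −78 → −45 °C; (+)-Ipc2BOMe, −78 °C; BF3·OEt2; 1, −78 °C; then NaOH, H2O2, 0 °C → rt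
Reagents that add atoms: none
Why: Brown (Z)-crotylboration through a closed chair transition state; the Z-crotyl geometry gives the syn C5-methyl/C6-hydroxyl pair and the (+)-Ipc ligands direct attack to the Re face of the aldehyde, which sets 5S and 6R (2R,3S in 6).

Step 2
Reactants: 6 (2R,3S)-1,1-dimethoxy-3-methylpent-4-en-2-ol
Product: 8 (2R,3S)-5-bromo-1,1-dimethoxy-3-methylpentan-2-ol, via zirconocene alkyl 7 (not isolated)
Conditions: Cp2Zr(H)Cl (2.2 equiv), THF, rt; then NBS, 0 °C
Reagents that add atoms: N-bromosuccinimide, O=C1CCC(=O)N1Br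
Why: Hydrozirconation–halogenation; one equivalent of Cp2Zr(H)Cl is consumed by the free hydroxyl, the second adds anti-Markovnikov to the terminal alkene, and NBS cleaves the primary C–Zr bond to the C3 bromide without touching the acetal or the stereocenters.

Step 3
Reactants: 9 2,3-dibromoprop-1-ene; 10 sodium methanesulfinate (MeSO2Na)
Product: 11 2-bromo-3-(methylsulfonyl)prop-1-ene
Conditions: MeOH, rt
Reagents that add atoms: none
Why: SN2 S-alkylation of the sulfinate at the allylic bromide; the vinylic bromide is inert.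

Step 4
Reactants: 11 2-bromo-3-(methylsulfonyl)prop-1-ene; 12 pent-4-ynal
Product: 13 (3R)-2-[(methylsulfonyl)methyl]hept-1-en-6-yn-3-ol
Conditions: CrCl2 (10 mol%), chiral oxazoline–sulfonamide ligand (Kishi type, antipode giving 3R, 11 mol%), proton sponge, NiCl2 (2 mol%), Mn, LiCl, Cp2ZrCl2, MeCN, rt; aq. work-up
Reagents that add atoms: none
Why: Catalytic asymmetric Nozaki–Hiyama–Kishi alkenylation; the alkenylchromium formed by Ni/Cr exchange adds to the aldehyde inside the chiral sulfonamide pocket and sets the C14 carbinol (3R in 13) by reagent control, a reaction established for 2-halo-1-alkenes and tolerant of sulfones and alkynes.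

Step 5
Reactants: 13 (3R)-2-[(methylsulfonyl)methyl]hept-1-en-6-yn-3-ol
Product: 14 tert-butyl(dimethyl){[(3R)-2-[(methylsulfonyl)methyl]hept-1-en-6-yn-3-yl]oxy}silane
Conditions: TBSCl, imidazole, DMF, rt
Reagents that add atoms: tert-butyldimethylsilyl chloride, C[Si](C)(Cl)C(C)(C)C
Why: Standard silylation protects the allylic C14 alcohol against the oxidation and bromination steps that follow.

Step 6
Reactants: 14 tert-butyl(dimethyl){[(3R)-2-[(methylsulfonyl)methyl]hept-1-en-6-yn-3-yl]oxy}silane; 15 oxirane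
Product: 18 (3E,7R)-7-[(tert-butyldimethylsilyl)oxy]-4-methyl-8-[(methylsulfonyl)methyl]nona-3,8-dien-1-ol, via alkenyldimethylalane 16 (not isolated), via lithium alkenylaluminate 17 (not isolated)
Conditions: Me3Al (3 equiv), Cp2ZrCl2 (25 mol%), CH2Cl2, 0 °C → rt; evaporate, hexane; n-BuLi, −78 °C; 15, THF, −78 → 0 °C; aq. NH4Cl
Reagents that add atoms: trimethylaluminium, C[Al](C)C
Why: Negishi Zr-catalysed syn-carboalumination of the terminal alkyne puts the methyl on the internal carbon and fixes the E-trisubstituted C10=C11 geometry; the derived aluminate opens oxirane with retention at the alkenyl carbon.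

Step 7
Reactants: 18 (3E,7R)-7-[(tert-butyldimethylsilyl)oxy]-4-methyl-8-[(methylsulfonyl)methyl]nona-3,8-dien-1-ol
Product: 19 (3E,7R)-7-[(tert-butyldimethylsilyl)oxy]-4-methyl-8-[(methylsulfonyl)methyl]nona-3,8-dienal
Conditions: Dess–Martin periodinane, NaHCO3, CH2Cl2, 0 °C
Reagents that add atoms: none
Why: Dess–Martin oxidation is non-basic, so the β,γ-unsaturated aldehyde is obtained without migration of the double bond into conjugation; it is used crude.

Step 8
Reactants: 19 (3E,7R)-7-[(tert-butyldimethylsilyl)oxy]-4-methyl-8-[(methylsulfonyl)methyl]nona-3,8-dienal; 20 methyl propiolate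
Product: 22 methyl (5E,9R)-9-[(tert-butyldimethylsilyl)oxy]-3-hydroxy-6-methyl-2-methylidene-10-[(methylsulfonyl)methyl]undeca-5,10-dienoate (C3 epimers), via (methoxycarbonylvinyl)diisobutylalane 21 (not isolated)
Conditions: 20, i-Bu2AlH, N-methylmorpholine N-oxide, THF, 0 °C; then 19, 0 °C → rt
Reagents that add atoms: none
Why: Vinylalumination, a non-basic Morita–Baylis–Hillman equivalent; 1,4-hydroalumination of methyl propiolate gives the α-alumino acrylate, which adds 1,2 to the aldehyde, and the new carbinol center is irrelevant because it is ionised in step 9.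

Step 9
Reactants: 22 methyl (5E,9R)-9-[(tert-butyldimethylsilyl)oxy]-3-hydroxy-6-methyl-2-methylidene-10-[(methylsulfonyl)methyl]undeca-5,10-dienoate
Product: 23 methyl (2Z,5E,9R)-2-(bromomethyl)-9-[(tert-butyldimethylsilyl)oxy]-6-methyl-10-[(methylsulfonyl)methyl]undeca-2,5,10-trienoate
Conditions: NBS, Me2S, CH2Cl2, 0 °C → rt
Reagents that add atoms: N-bromosuccinimide, O=C1CCC(=O)N1Br
Why: Corey–Kim-type SN2′ bromination of the Baylis–Hillman alcohol; bromide attacks the CH2 terminus of the alkoxysulfonium salt with allylic transposition and gives the thermodynamically preferred (Z)-2-(bromomethyl)enoate.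

Step 10
Reactants: 8 (2R,3S)-5-bromo-1,1-dimethoxy-3-methylpentan-2-ol; 23 methyl (2Z,5E,9R)-2-(bromomethyl)-9-[(tert-butyldimethylsilyl)oxy]-6-methyl-10-[(methylsulfonyl)methyl]undeca-2,5,10-trienoate
Product: 26 (4S,5R)-5-[(1R,2S)-4-bromo-1-hydroxy-2-methylbutyl]-4-{(2E,6R)-6-[(tert-butyldimethylsilyl)oxy]-3-methyl-7-[(methylsulfonyl)methyl]octa-2,7-dien-1-yl}-3-methylideneoxolan-2-one, via hydroxy aldehyde 24 (not isolated), via hydroxy ester 25 (not isolated)
Conditions: 8, 1 M HCl, THF, 40 °C; NaHCO3 to pH 6; 23, In powder, THF/H2O 1:1, rt; then TsOH (cat.), CH2Cl2, rt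
Reagents that add atoms: water, O
Why: Indium-mediated Barbier allylation in water followed by lactonization; indium chelates the free C6 hydroxyl and the aldehyde (Cram-chelate attack gives the 6,7-syn diol, 7R), the (Z)-allylindium reacts through its γ-carbon in a chair-like transition state to give the 7,8-syn adduct (8S), and the C7 hydroxyl closes the cis-fused α-methylene-γ-lactone.

Step 11
Reactants: 26 the α-methylene lactone of step 10; 10 sodium methanesulfinate (MeSO2Na)
Product: 27 (3RS,4S,5R)-5-[(1R,2S)-4-bromo-1-hydroxy-2-methylbutyl]-4-{(2E,6R)-6-[(tert-butyldimethylsilyl)oxy]-3-methyl-7-[(methylsulfonyl)methyl]octa-2,7-dien-1-yl}-3-[(methylsulfonyl)methyl]oxolan-2-one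
Conditions: 10, AcOH, EtOH/H2O, 40 °C
Reagents that add atoms: none
Why: Sulfa-Michael addition of methanesulfinic acid masks the α-methylene lactone as a β-sulfonyl lactone (both C15 epimers converge in step 14), so that no radical acceptor lies within reach of C3 in the key step.

Step 12
Reactants: 27 the sulfinate-masked lactone of step 11
Product: 28 (3RS,4S,5R)-5-[(1R,2S)-4-bromo-1-hydroxy-2-methylbutyl]-4-({(2R,3R)-3-[(3R)-3-[(tert-butyldimethylsilyl)oxy]-4-[(methylsulfonyl)methyl]pent-4-en-1-yl]-3-methyloxiran-2-yl}methyl)-3-[(methylsulfonyl)methyl]oxolan-2-one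
Conditions: D-fructose-derived Shi ketone (0.5 equiv), KHSO5 (as 2KHSO5·KHSO4·K2SO4), NaHCO3 (pH 8), Bu4NHSO4 (cat.), MeCN/dimethoxymethane/H2O, 0 °C
Reagents that add atoms: potassium peroxymonosulfate (KHSO5), [K+].[O-]S(=O)(=O)OO
Why: Shi asymmetric epoxidation; the chiral dioxirane attacks the only electron-rich alkene (E-trisubstituted C10=C11) through the spiro transition state and gives the 10R,11R oxirane by reagent control, while the electron-poor allyl sulfone alkene and the bromide do not react and pH 8 keeps the masked lactone intact.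

Step 13
Reactants: 28 the bromo epoxide of step 12
Product: 29 (5S,6R,7R,8S,10R,11R,14R)-14-O-(tert-butyldimethylsilyl)-15-[(methylsulfonyl)methyl] macrocycle: the target ring system with a silyl ether at C14 and CH–CH2SO2Me in place of C=CH2 at C15
Conditions: Bu3SnSnBu3 (1.5 equiv), hν (sunlamp), PhH, 80 °C, 28 added by syringe pump to 2 mM
Reagents that add atoms: none
Why: Proposed new method: Bu3Sn• from photolysis of the ditin abstracts bromine from C3; the primary radical has no hydrogen donor and no nearby acceptor (the lactone methylene is masked), so it adds 14-endo to the unsubstituted CH2 terminus (C2) of the 2-(methylsulfonylmethyl)allyl unit, and the tertiary adduct radical at C1 irreversibly expels MeSO2•, which forms the C1 exocyclic methylene and regenerates Bu3Sn• from the ditin; stannyl attack on the allyl sulfone only gives the corresponding allylstannane, an equally competent acceptor; no stereocenter is formed; the closest known reactions are Keck- and Zard-type intermolecular radical allylations with allyl stannanes and allyl sulfones and Porter/Pattenden endo-selective radical macrocyclizations.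

Step 14
Reactants: 29 the masked, silylated macrocycle of step 13
Product: 30 CNP0124069.1, (5S,6R,7R,8S,10R,11R,14R)-configured target (6,14-dihydroxy-5,11-dimethyl-1,15-dimethylidene-10,11-epoxy 14-membered carbocycle with the C7–O/C8–C15 cis-fused γ-lactone)
Conditions: Bu4NF (4 equiv), THF, 0 °C → rt
Reagents that add atoms: none
Why: Fluoride cleaves the silyl ether and, acting as a base, triggers E1cB loss of methanesulfinate from the β-sulfonyl lactone, which unveils the α-methylene-γ-butyrolactone without touching any stereocenter.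

**Compound list**

1 | 2,2-dimethoxyacetaldehyde | COC(OC)C=O | starting material
2 | (Z)-but-2-ene | C/C=C\C | starting material
3 | (Z)-crotylpotassium | C/C=C\C[K] | intermediate (not isolated)
4 | (+)-B-[(Z)-but-2-enyl]diisopinocampheylborane (Ipc groups from (−)-α-pinene) | C/C=C\CB([C@H]1C[C@H]2C[C@@H]([C@@H]1C)C2(C)C)[C@H]1C[C@H]2C[C@@H]([C@@H]1C)C2(C)C | intermediate (not isolated)
5 | (2R,3S)-1,1-dimethoxy-3-methylpent-4-en-2-yl diisopinocampheylborinate | COC(OC)[C@H](OB([C@H]1C[C@H]2C[C@@H]([C@@H]1C)C2(C)C)[C@H]1C[C@H]2C[C@@H]([C@@H]1C)C2(C)C)[C@@H](C)C=C | intermediate (not isolated)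
6 | (2R,3S)-1,1-dimethoxy-3-methylpent-4-en-2-ol | COC(OC)[C@H](O)[C@@H](C)C=C | intermediate
7 | O,C5-bis[chlorobis(cyclopentadienyl)zirconium] derivative of (2R,3S)-1,1-dimethoxy-3-methylpentan-2-ol | COC(OC)[C@H](O[Zr](Cl)(C1C=CC=C1)C1C=CC=C1)[C@@H](C)CC[Zr](Cl)(C1C=CC=C1)C1C=CC=C1 | intermediate (not isolated)
8 | (2R,3S)-5-bromo-1,1-dimethoxy-3-methylpentan-2-ol | COC(OC)[C@H](O)[C@@H](C)CCBr | intermediate
9 | 2,3-dibromoprop-1-ene | C=C(Br)CBr | starting material
10 | sodium methanesulfinate (MeSO2Na) | [Na+].CS(=O)[O-] | starting material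
11 | 2-bromo-3-(methylsulfonyl)prop-1-ene | C=C(Br)CS(C)(=O)=O | intermediate
12 | pent-4-ynal | C#CCCC=O | starting material
13 | (3R)-2-[(methylsulfonyl)methyl]hept-1-en-6-yn-3-ol | C#CCC[C@@H](O)C(=C)CS(C)(=O)=O | intermediate
14 | tert-butyl(dimethyl){[(3R)-2-[(methylsulfonyl)methyl]hept-1-en-6-yn-3-yl]oxy}silane | C#CCC[C@@H](O[Si](C)(C)C(C)(C)C)C(=C)CS(C)(=O)=O | intermediate
15 | oxirane | C1CO1 | starting material
16 | (E)-alkenyldimethylalane from syn-carboalumination of 14 | C[Al](C)/C=C(\C)CC[C@@H](O[Si](C)(C)C(C)(C)C)C(=C)CS(C)(=O)=O | intermediate (not isolated)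
17 | lithium butyl(dimethyl)[(E)-alkenyl]aluminate derived from 16 | [Li+].CCCC[Al-](C)(C)/C=C(\C)CC[C@@H](O[Si](C)(C)C(C)(C)C)C(=C)CS(C)(=O)=O | intermediate (not isolated)
18 | (3E,7R)-7-[(tert-butyldimethylsilyl)oxy]-4-methyl-8-[(methylsulfonyl)methyl]nona-3,8-dien-1-ol | OCC/C=C(\C)CC[C@@H](O[Si](C)(C)C(C)(C)C)C(=C)CS(C)(=O)=O | intermediate
19 | (3E,7R)-7-[(tert-butyldimethylsilyl)oxy]-4-methyl-8-[(methylsulfonyl)methyl]nona-3,8-dienal | O=CC/C=C(\C)CC[C@@H](O[Si](C)(C)C(C)(C)C)C(=C)CS(C)(=O)=O | intermediate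
20 | methyl propiolate | C#CC(=O)OC | starting material
21 | [1-(methoxycarbonyl)vinyl]diisobutylalane | C=C(C(=O)OC)[Al](CC(C)C)CC(C)C | intermediate (not isolated)
22 | methyl (5E,9R)-9-[(tert-butyldimethylsilyl)oxy]-3-hydroxy-6-methyl-2-methylidene-10-[(methylsulfonyl)methyl]undeca-5,10-dienoate (C3 epimers) | COC(=O)C(=C)C(O)C/C=C(\C)CC[C@@H](O[Si](C)(C)C(C)(C)C)C(=C)CS(C)(=O)=O | intermediate
23 | methyl (2Z,5E,9R)-2-(bromomethyl)-9-[(tert-butyldimethylsilyl)oxy]-6-methyl-10-[(methylsulfonyl)methyl]undeca-2,5,10-trienoate | COC(=O)/C(CBr)=C/C/C=C(\C)CC[C@@H](O[Si](C)(C)C(C)(C)C)C(=C)CS(C)(=O)=O | intermediate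
24 | (2R,3S)-5-bromo-2-hydroxy-3-methylpentanal | O=C[C@H](O)[C@@H](C)CCBr | intermediate (not isolated)
25 | methyl (3S,4R,5R,6S)-8-bromo-3-{(2E,6R)-6-[(tert-butyldimethylsilyl)oxy]-3-methyl-7-[(methylsulfonyl)methyl]octa-2,7-dien-1-yl}-4,5-dihydroxy-6-methyl-2-methylideneoctanoate | BrCC[C@H](C)[C@@H](O)[C@H](O)[C@H](C(=C)C(=O)OC)C/C=C(\C)CC[C@@H](O[Si](C)(C)C(C)(C)C)C(=C)CS(C)(=O)=O | intermediate (not isolated)
26 | (4S,5R)-5-[(1R,2S)-4-bromo-1-hydroxy-2-methylbutyl]-4-{(2E,6R)-6-[(tert-butyldimethylsilyl)oxy]-3-methyl-7-[(methylsulfonyl)methyl]octa-2,7-dien-1-yl}-3-methylideneoxolan-2-one | BrCC[C@H](C)[C@@H](O)[C@@H]1OC(=O)C(=C)[C@@H]1C/C=C(\C)CC[C@@H](O[Si](C)(C)C(C)(C)C)C(=C)CS(C)(=O)=O | intermediate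
27 | (3RS,4S,5R)-5-[(1R,2S)-4-bromo-1-hydroxy-2-methylbutyl]-4-{(2E,6R)-6-[(tert-butyldimethylsilyl)oxy]-3-methyl-7-[(methylsulfonyl)methyl]octa-2,7-dien-1-yl}-3-[(methylsulfonyl)methyl]oxolan-2-one | BrCC[C@H](C)[C@@H](O)[C@@H]1OC(=O)C(CS(C)(=O)=O)[C@@H]1C/C=C(\C)CC[C@@H](O[Si](C)(C)C(C)(C)C)C(=C)CS(C)(=O)=O | intermediate
28 | (3RS,4S,5R)-5-[(1R,2S)-4-bromo-1-hydroxy-2-methylbutyl]-4-({(2R,3R)-3-[(3R)-3-[(tert-butyldimethylsilyl)oxy]-4-[(methylsulfonyl)methyl]pent-4-en-1-yl]-3-methyloxiran-2-yl}methyl)-3-[(methylsulfonyl)methyl]oxolan-2-one | BrCC[C@H](C)[C@@H](O)[C@@H]1OC(=O)C(CS(C)(=O)=O)[C@@H]1C[C@H]1O[C@]1(C)CC[C@@H](O[Si](C)(C)C(C)(C)C)C(=C)CS(C)(=O)=O | intermediate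
29 | (5S,6R,7R,8S,10R,11R,14R)-14-O-(tert-butyldimethylsilyl)-15-[(methylsulfonyl)methyl] macrocycle (target ring system, silyl ether at C14, CH–CH2SO2Me at C15, C15 epimers) | C=C1CCC[C@H](C)[C@@H](O)[C@@H]2OC(=O)C(CS(C)(=O)=O)[C@@H]2C[C@H]2O[C@]2(C)CC[C@H]1O[Si](C)(C)C(C)(C)C | intermediate
30 | CNP0124069.1, (5S,6R,7R,8S,10R,11R,14R) | C=C1CCC[C@H](C)[C@@H](O)[C@@H]2OC(=O)C(=C)[C@@H]2C[C@H]2O[C@]2(C)CC[C@H]1O | target

**Step count and risks**

Total step count: 14. Longest linear sequence: 12 steps (steps 3 to 14, from 9 and 10 through 11).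

Most likely to fail, first: step 13. Addition of a primary radical to a non-conjugated allyl sulfone is slow for a 14-membered closure and competes with 1,5-hydrogen transfer from C7–H and with simple reduction. The fallback activates the acceptor as an enone and sets C14 afterwards; it sets out from 27 and comes back at 30. HF·pyridine/pyridine in THF at 0 °C removes the silyl group from 27 and gives the C14 allylic alcohol F1. Shi epoxidation as in step 12 gives the epoxy diol F2. MnO2 in CH2Cl2 oxidizes only the allylic C14 carbinol and gives the 2-(methylsulfonylmethyl)enone F3, whose conjugated acceptor should react far faster with alkyl radicals. The same Bu3SnSnBu3/hν conditions then close the ring to the macrocyclic enone F4. (S)-Me-CBS oxazaborolidine with catecholborane at −78 °C reduces the ketone under reagent control to the 14R alcohol F5. DBU in CH2Cl2 at 0 °C eliminates methanesulfinate and delivers 30.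

Second: step 4. The alkenylchromium carries an allylic sulfone and may eliminate to an allene, and the enantioselectivity with this bromide is untested. The fallback builds the C14 carbinol by ketone reduction and introduces the sulfone last; it sets out from 12 and comes back at 14. Isopropenylmagnesium bromide (CH2=C(CH3)MgBr) adds to 12 and gives racemic 2-methylhept-1-en-6-yn-3-ol F6. Dess–Martin oxidation gives 2-methylhept-1-en-6-yn-3-one F7. (S)-Me-CBS oxazaborolidine with catecholborane (which spares the alkyne) gives (3R)-2-methylhept-1-en-6-yn-3-ol F8. TBSCl/imidazole gives the silyl ether F9. Ene-type allylic chlorination (NCS, cat. PhSeCl) moves the double bond toward the methyl group and gives the allylic chloride F10. MeSO2Na (10) with cat. NaI in DMF displaces the chloride and gives 14.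

Third: step 10. The diastereoselectivity of the aqueous Barbier reaction rests on chelation by the free C6 hydroxyl, and the hydroxy aldehyde is prone to oligomerize. The fallback uses a Lewis-acid-mediated allylstannane addition to a protected aldehyde; it sets out from 8 and 23 and comes back at 26. Bu3SnLi/CuBr·SMe2 displaces the bromide of 23 at the CH2Br carbon and gives the 2-(tributylstannylmethyl)enoate F11. 4-Methoxybenzyl trichloroacetimidate with cat. CSA protects 8 as the PMB ether F12, and aqueous acid hydrolysis of the acetal gives the α-PMB-oxy aldehyde F13. MgBr2·OEt2 in CH2Cl2 at −78 °C chelates F13 and promotes anti-SE2′ addition of F11 to give the syn,syn hydroxy ester F14, which lactonizes with cat. TsOH to the PMB-protected lactone F15. DDQ in wet CH2Cl2 removes the PMB group and gives 26.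

**Further compounds**

F1 | step 13 | desilylated 27 (free C14 allylic alcohol, masked lactone, bromide) | BrCC[C@H](C)[C@@H](O)[C@@H]1OC(=O)C(CS(C)(=O)=O)[C@@H]1C/C=C(\C)CC[C@@H](O)C(=C)CS(C)(=O)=O
F2 | step 13 | (10R,11R)-epoxide of F1 | BrCC[C@H](C)[C@@H](O)[C@@H]1OC(=O)C(CS(C)(=O)=O)[C@@H]1C[C@H]1O[C@]1(C)CC[C@@H](O)C(=C)CS(C)(=O)=O
F3 | step 13 | C14 ketone of F2 (2-(methylsulfonylmethyl)enone) | BrCC[C@H](C)[C@@H](O)[C@@H]1OC(=O)C(CS(C)(=O)=O)[C@@H]1C[C@H]1O[C@]1(C)CCC(=O)C(=C)CS(C)(=O)=O
F4 | step 13 | macrocyclic C14 enone with masked lactone | C=C1CCC[C@H](C)[C@@H](O)[C@@H]2OC(=O)C(CS(C)(=O)=O)[C@@H]2C[C@H]2O[C@]2(C)CCC1=O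
F5 | step 13 | macrocyclic (14R)-alcohol with masked lactone | C=C1CCC[C@H](C)[C@@H](O)[C@@H]2OC(=O)C(CS(C)(=O)=O)[C@@H]2C[C@H]2O[C@]2(C)CC[C@H]1O
F6 | step 4 | racemic 2-methylhept-1-en-6-yn-3-ol | C#CCCC(O)C(C)=C
F7 | step 4 | 2-methylhept-1-en-6-yn-3-one | C#CCCC(=O)C(C)=C
F8 | step 4 | (3R)-2-methylhept-1-en-6-yn-3-ol | C#CCC[C@@H](O)C(C)=C
F9 | step 4 | tert-butyl(dimethyl){[(3R)-2-methylhept-1-en-6-yn-3-yl]oxy}silane | C#CCC[C@@H](O[Si](C)(C)C(C)(C)C)C(C)=C
F10 | step 4 | tert-butyl{[(3R)-2-(chloromethyl)hept-1-en-6-yn-3-yl]oxy}dimethylsilane | C#CCC[C@@H](O[Si](C)(C)C(C)(C)C)C(=C)CCl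
F11 | step 10 | methyl (2Z,5E,9R)-9-[(tert-butyldimethylsilyl)oxy]-6-methyl-10-[(methylsulfonyl)methyl]-2-[(tributylstannyl)methyl]undeca-2,5,10-trienoate | COC(=O)/C(C[Sn](CCCC)(CCCC)CCCC)=C/C/C=C(\C)CC[C@@H](O[Si](C)(C)C(C)(C)C)C(=C)CS(C)(=O)=O
F12 | step 10 | (2R,3S)-5-bromo-1,1-dimethoxy-2-[(4-methoxybenzyl)oxy]-3-methylpentane | COC(OC)[C@H](OCc1ccc(OC)cc1)[C@@H](C)CCBr
F13 | step 10 | (2R,3S)-5-bromo-2-[(4-methoxybenzyl)oxy]-3-methylpentanal | O=C[C@H](OCc1ccc(OC)cc1)[C@@H](C)CCBr
F14 | step 10 | C6-O-PMB ether of hydroxy ester 25 | BrCC[C@H](C)[C@@H](OCc1ccc(OC)cc1)[C@H](O)[C@H](C(=C)C(=O)OC)C/C=C(\C)CC[C@@H](O[Si](C)(C)C(C)(C)C)C(=C)CS(C)(=O)=O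
F15 | step 10 | C6-O-PMB ether of lactone 26 | BrCC[C@H](C)[C@@H](OCc1ccc(OC)cc1)[C@@H]1OC(=O)C(=C)[C@@H]1C/C=C(\C)CC[C@@H](O[Si](C)(C)C(C)(C)C)C(=C)CS(C)(=O)=O
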